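## Structural features

The target is a C27 apocarotenoid acid (azafrin) with a single carbocycle, the cyclohexane ring A (C1–C6), joined through C6 to an unbranched all-E heptaene chain (C7 to C11') that carries methyl groups at C9, C13 and C13' and ends in the C10' carboxylic acid. Ring A bears a gem-dimethyl group at C1 and two tertiary carbinols, C5 (with a methyl group) and C6 (with the chain); these adjacent, fully substituted carbons are the only stereocentres, both R, and their hydroxyl groups are trans. The C6 carbinol is allylic to the whole polyene, so acid ionises it easily and opens the way to dehydration at C5 or pinacol-type shifts; the glycol can be cleaved by strong oxidants; the polyene is sensitive to light, oxygen and acid. Whenever a carbonyl group is conjugated with C6 through the chain, a C5 alkoxide could break the C5–C6 bond in a vinylogous retro-aldol sense, which speaks against strong bases on such intermediates. The seven double bonds must all be E, and the trisubstituted ones (C9=C10, C13=C14, C13'=C14') are those that olefination chemistry scrambles most readily. The real difficulty, however, is the absolute configuration of two contiguous tetrasubstituted oxygen-bearing carbons with no neighbouring stereocentre or functional handle, in a trans arrangement that a syn-dihydroxylation cannot deliver. The key step exploits that the trans C5/C6 diol of ring A is the anti-hydration product of the 5,6-oxide of a β-ionone ring: because either oxirane carbon can be the one attacked, both enantiomers of the racemic oxide can be steered to the same (5R,6R)-diol.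

## Logic of the disconnections

16 from 14 (through 15): the acyl C–O bond of the carboxylic acid is traced back to an ethyl ester. A free acid would quench the phosphorus carbanions that build the chain, and the ethyl group arrives with 5 at no cost. The gain is in handling only. The demand is a hydrolysis and an acidification mild enough for the tertiary allylic C6 carbinol and the heptaene.

14 from 8 and 13: the C11=C12 double bond is cut. It is a disubstituted E-alkene, the type an aldehyde and a stabilised allylic phosphonate deliver best, and the cut divides C27 into C15 and C12 halves of similar size. The chiral diol sits on the electrophile, so it never has to pass through an allylic halide or phosphonium salt, whose preparation would need acid. The forward step must be E-selective at C11=C12, must keep 13E in the delocalised carbanion, and must tolerate two free tertiary hydroxyl groups.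

8 from 7, 6, and then 4 and 5: the aldehyde is taken back through the alcohol to the ester (C11 oxidation level), and the C9=C10 double bond is cut. This reduces the C15 half to the C13 methyl ketone and a C2 phosphonate. The demands are E-selectivity in the olefination of a ketone, and an oxidation that takes a primary allylic alcohol but leaves a di-tertiary glycol intact.

4 from 2 and 3: the C5–O bond (when traced to 2) or the C6–O bond (when traced to 3) is cut, with the other oxygen remaining from the oxirane. This removes both stereocentres in one operation and leaves a racemic oxide that needs no asymmetric synthesis. The forward step must add water anti, and at opposite carbons in the two enantiomers.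

2 and 3 from 1: both oxirane C–O bonds are removed from each enantiomer, leading to the commercial C13 ketone. One achiral epoxidation in one flask delivers both, 2 by attack on one face of the ring alkene (step 1) and 3 by attack on the other (step 2). The forward reaction must take the electron-rich ring alkene and spare the enone alkene, and must not let the acid by-product open the oxide.

13 from 12, 11, 10, and then 9 and 5: the C12–P bond, the C12–Br bond and the C12–H bond (reduction) are undone in turn, and then the C11'=C12' double bond is cut. The three central double bonds come ready-made and E-configured from the symmetric C10 dialdehyde. The price is that one of two identical aldehyde groups must be olefinated while the other is kept for the phosphonate.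

## Other disconnections considered

Alternative 1: The cut is the C5–C6 bond of ring A at the ketol oxidation level, which unravels the ring to the acyclic keto-aldehyde A1 (2,2-dimethyl-6-oxoheptanal). In the forward key step a chiral triazolylidene carbene adds to the aldehyde of A1, the acyl-anion equivalent attacks the methyl ketone, and the six-membered ketol A2 ((R)-2-hydroxy-2,6,6-trimethylcyclohexan-1-one) forms with C5 set by the catalyst.
- In its favour: this is small-molecule catalysis of an established class (intramolecular aldehyde–ketone benzoin closure to cyclic tertiary ketols). The catalyst exists in both mirror-image forms and needs no protein engineering. On precedent and predictability of the stereo-defining event it is the better of the two plans.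
- Against it here: the acyl donor is a neopentyl aldehyde, slow to form the enaminol intermediate. The acceptor is a dialkyl ketone whose two faces differ only by methyl versus a methylene chain. Only C5 is set. C6 would have to be made afterwards by adding a four-carbon alkenyl or alkynyl nucleophile to the carbonyl group of A2, which lies between two fully substituted carbons, and the nucleophile would have to enter cis to the C5 hydroxyl group, a preference that neither chelation nor sterics clearly dictates. The side chain then still has to be brought to the level of 4.
- Structure: the chosen plan imports the whole C13 skeleton with its E-enone from 1 and touches only C5 and C6, whereas this plan builds the ring and then re-attaches C7–C10.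
- Mechanism: C–C bond formation under catalyst control for one centre, against C–O bond formation under enzyme control for two.
- Step economy: 4 is reached from 1 in two flask operations (steps 1 to 3) in the chosen plan. Through A1 and A2 it would be about seven (A1 is not a catalogue compound).

Alternative 2: The cuts are the C10–C11 bond and the C9–CH3 bond. In the forward key step the terminal alkyne of the bis-silylated enyne A3 ((1R,2R)-1-[(E)-but-1-en-3-ynyl]-2,6,6-trimethyl-1,2-bis(trimethylsilyloxy)cyclohexane) undergoes Cp2ZrCl2-catalysed syn-methylalumination with AlMe3. Transmetalation with ZnCl2 and coupling with the iodo-pentaenoate A4 under the zerovalent palladium complex Pd(PPh3)4 would then give A5, the bis(trimethylsilyl) ether of the methyl ester of the target.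
- In its favour: the syn carbometalation fixes the 9E trisubstituted alkene, and the coupling retains the geometry of both partners. On geometric purity at C9=C10 and C11=C12 this alternative is better than the chosen plan, whose step 4 is expected to give some 9Z isomer.
- Against it here: it leaves the stereochemical problem untouched. A3 still needs the (5R,6R)-diol, so it complements step 3 and does not replace it. The diol must be masked; the C6 silyl ether is tertiary and allylic and is exposed to the Lewis acid AlMe3, which can ionise such ethers and transfer a methyl group. A4 is a light-sensitive polyenyl iodide with its own synthesis, of about the length of that of 13.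
- Structure: the C15 + C12 division is essentially the same as in the chosen plan, so convergence is equal.
- Mechanism: organometallic C–C coupling with retention, against carbonyl olefination with partial E/Z control.
- Step economy: A3 from 4 needs silylation and a ketone-to-alkyne conversion, followed by coupling, desilylation and hydrolysis. This is likely two or three steps longer overall.

Alternative 3: The cut is the central C15=C15' double bond, traced to the bis-allylic sulfone A6 with a C15–SO2–C15' bridge. In the forward key step a carbon next to sulfur in A6 is halogenated by base and CBr2F2, a 1,3-elimination closes a three-membered sulfone ring, and this ring expels its sulfur bridge to leave the central alkene of A7, the methyl ester of the target.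
- In its favour: sulfones are stable and storable. No phosphorus carbanion is generated next to a trisubstituted alkene, so 13E and 13'E are not put at risk; on this point it is better than step 11 of the chosen plan. A 15Z by-product would be an unhindered central cis bond that equilibrates readily to E, which makes it at least the equal of step 11 in the geometry of the new bond.
- Against it here: the medium is strongly basic and halogenating in the presence of a free glycol and a growing heptaene, and dihalocarbene-type side reactions on the polyene are conceivable. The oxidation at sulfur that leads to A6 must spare the polyene. The halves are unbalanced (C20 and C7). The C20 portion of A6 must be made from 8 by a further chain extension and then activated at an allylic position, in a molecule that ionises at C6 under acid.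
- Structure and mechanism: it addresses only the chain, as the chosen Horner–Wadsworth–Emmons coupling does, and sets no stereocentre.
- Step economy: about four or five steps more than the chosen plan.

Key step: step 3

Assumption: the epoxide hydrolase variant needed in step 3 is not an off-the-shelf catalyst; it is taken to be obtained by screening and directed evolution of limonene-1,2-epoxide hydrolase, and the route is written for that variant.

Remark on the epoxidation: the achiral peracid attacks both faces of the ring alkene of 1 in one flask, so steps 1 and 2 are a single laboratory operation, written once for each enantiomer of the oxide.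

Remark on stereochemistry: positions follow carotenoid numbering (ring C1–C6, chain from C7, primed numbers from the acid end). The ring carbons of 16 are (5R,6R) with trans hydroxyl groups; 2 is (5S,6R) and 3 is (5R,6S). The CIP ranking at C5 and at C6 is the same in oxide and diol, so only the attacked carbon changes its descriptor and both openings lead to (5R,6R).

Remark on handling: all polyene operations (steps 7 to 12) are run under argon in dim light.

## Route

Step 1
Reactants: 1 β-ionone, (E)-4-(2,6,6-trimethylcyclohex-1-en-1-yl)but-3-en-2-one
Product: 2 (5S,6R)-5,6-epoxy-5,6-dihydro-β-ionone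
Conditions: mCPBA (1.1 equiv), NaHCO3, CH2Cl2, 0 °C
Reagents that add atoms: 3-chloroperbenzoic acid (mCPBA), O=C(OO)c1cccc(Cl)c1
Why: Prilezhaev epoxidation; the peracid should take the electron-rich tetrasubstituted C5=C6 alkene far faster than the electron-poor C7=C8 enone alkene, and the NaHCO3 buffer keeps the acid-labile oxide from rearranging. Syn delivery of oxygen to one face of the planar alkene gives 2; the achiral reagent cannot tell the two faces apart, so 2 is expected as one half of a racemate and no stereocontrol is sought.

Step 2
Reactants: 1 β-ionone, (E)-4-(2,6,6-trimethylcyclohex-1-en-1-yl)but-3-en-2-one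
Product: 3 (5R,6S)-5,6-epoxy-5,6-dihydro-β-ionone
Conditions: mCPBA (1.1 equiv), NaHCO3, CH2Cl2, 0 °C (same flask and same operation as step 1); aq. Na2SO3, aq. NaHCO3 wash
Reagents that add atoms: 3-chloroperbenzoic acid (mCPBA), O=C(OO)c1cccc(Cl)c1
Why: the same Prilezhaev epoxidation on the opposite face of the C5=C6 alkene should give the mirror-image oxide 3 at the same rate as 2. The two are collected together as the racemic cis-fused oxide and carried into step 3 as that mixture.

Step 3
Reactants: 2 (5S,6R)-5,6-epoxy-5,6-dihydro-β-ionone; 3 (5R,6S)-5,6-epoxy-5,6-dihydro-β-ionone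
Product: 4 (5R,6R)-5,6-dihydroxy-5,6-dihydro-β-ionone, (E)-4-[(1R,2R)-1,2-dihydroxy-2,6,6-trimethylcyclohexyl]but-3-en-2-one
Conditions: racemate of 2 and 3, evolved limonene-1,2-epoxide hydrolase variant (cell-free lysate, no nicotinamide cofactor), KH2PO4/K2HPO4 buffer pH 7.4, 10 vol% DMSO, 30 °C
Reagents that add atoms: water, O
Why: Proposed new method: in enzymes of the limonene-1,2-epoxide hydrolase fold, general-acid catalysis by an aspartic acid on the oxirane oxygen is concerted with delivery of an aspartate-activated water molecule to the carbon opposite the breaking C–O bond, without a covalent enzyme intermediate; the closest known reaction type is the enantioconvergent hydrolysis of racemic trisubstituted 1-methylcyclohexene oxides by this enzyme and its evolved variants, whereas a tetrasubstituted oxide such as 2 or 3 has not been shown as a substrate. No ring is closed: the oxirane opens and a single C–O bond forms in each molecule. In 2 water has to enter at C5 (S becomes R, C6 stays R) and in 3 at C6 (S becomes R, C5 stays R), so both enantiomers converge on the trans-(5R,6R)-diol 4. Both stereocentres are thus set by the enzyme, their absolute sense by the fixed position of the catalytic water relative to the proton donor and their trans relationship by the back-side trajectory. The selectivity needed is opposite regioselectivity in the two enantiomers, and the substrate cannot supply it (in both, C5 is the less shielded carbon and the better at carrying positive charge, while C6 is neopentyl and next to an electron-poor alkene). What the substrate does contribute is a conformationally unlocked half-chair that allows diaxial opening at either carbon and a compact hydrophobic C13 shape whose mirror-image binding modes exchange the places of C5 and C6 in front of the water; the pocket has to be evolved to enforce this, and attack at C6 of 3 is the demanding half. The neutral buffer suppresses acid-triggered rearrangement of the oxide, and a cofactor-free enzyme preparation leaves the enone unreduced.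

Step 4
Reactants: 4 (5R,6R)-5,6-dihydroxy-5,6-dihydro-β-ionone; 5 triethyl phosphonoacetate
Product: 6 ethyl (2E,4E)-5-[(1R,2R)-1,2-dihydroxy-2,6,6-trimethylcyclohexyl]-3-methylpenta-2,4-dienoate
Conditions: 5 (2.5 equiv), NaH (2.4 equiv), THF, 0 °C; then 4, 0 to 45 °C
Reagents that add atoms: none
Why: Horner–Wadsworth–Emmons olefination of a methyl ketone, as practised on β-ionone itself; the preformed stabilised phosphonate anion is far too weak a base to deprotonate the tertiary alcohols, so no alkoxide is available for ring fragmentation. Reversible addition and the larger dienyl substituent should favour the 9E ester; the minor 9Z isomer is to be removed by chromatography.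

Step 5
Reactants: 6 ethyl (2E,4E)-5-[(1R,2R)-1,2-dihydroxy-2,6,6-trimethylcyclohexyl]-3-methylpenta-2,4-dienoate
Product: 7 (1R,2R)-1-[(1E,3E)-5-hydroxy-3-methylpenta-1,3-dien-1-yl]-2,6,6-trimethylcyclohexane-1,2-diol
Conditions: i-Bu2AlH (5 equiv), CH2Cl2, −78 to −20 °C; aq. potassium sodium tartrate (KNaC4H4O6)
Reagents that add atoms: none
Why: 1,2-reduction of a conjugated ester to the allylic alcohol by i-Bu2AlH without touching the diene; two further equivalents are taken up by the hydroxyl groups as aluminium alkoxides and released on tartrate work-up. No stereocentre or double-bond geometry is affected.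

Step 6
Reactants: 7 (1R,2R)-1-[(1E,3E)-5-hydroxy-3-methylpenta-1,3-dien-1-yl]-2,6,6-trimethylcyclohexane-1,2-diol
Product: 8 (2E,4E)-5-[(1R,2R)-1,2-dihydroxy-2,6,6-trimethylcyclohexyl]-3-methylpenta-2,4-dienal
Conditions: IBX (1.5 equiv), DMSO, rt
Reagents that add atoms: none
Why: IBX oxidation; the pentavalent iodine reagent should oxidise the primary allylic alcohol to the dienal, cannot oxidise the two tertiary carbinols, and at room temperature has little tendency to cleave a hindered trans di-tertiary glycol. Activated MnO2, Pb(OAc)4 and NaIO4, which can cleave vicinal diols, are avoided for that reason.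

Step 7
Reactants: 9 (2E,4E,6E)-2,7-dimethylocta-2,4,6-trienedial; 5 triethyl phosphonoacetate
Product: 10 ethyl (2E,4E,6E,8E)-4,9-dimethyl-10-oxodeca-2,4,6,8-tetraenoate
Conditions: 5 (1.0 equiv), NaH (1.0 equiv), THF, 0 °C; added slowly to 9 (2.0 equiv), THF, −20 to 0 °C
Reagents that add atoms: none
Why: Horner–Wadsworth–Emmons olefination of an aldehyde with a stabilised phosphonate, E-selective through the reversible addition step. Slow addition of one equivalent of the anion to an excess of the symmetric dialdehyde should favour mono-olefination, and unreacted 9 is recovered.

Step 8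
Reactants: 10 ethyl (2E,4E,6E,8E)-4,9-dimethyl-10-oxodeca-2,4,6,8-tetraenoate
Product: 11 ethyl (2E,4E,6E,8E)-10-hydroxy-4,9-dimethyldeca-2,4,6,8-tetraenoate
Conditions: NaBH4, EtOH/THF, 0 °C
Reagents that add atoms: none
Why: chemoselective 1,2-reduction of the conjugated aldehyde by NaBH4 in the presence of the much less electrophilic conjugated ester, the standard way from polyenals to polyenols.

Step 9
Reactants: 11 ethyl (2E,4E,6E,8E)-10-hydroxy-4,9-dimethyldeca-2,4,6,8-tetraenoate
Product: 12 ethyl (2E,4E,6E,8E)-10-bromo-4,9-dimethyldeca-2,4,6,8-tetraenoate
Conditions: PBr3 (0.4 equiv), pyridine (cat.), Et2O, −10 to 0 °C; used crude at once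
Reagents that add atoms: phosphorus tribromide, BrP(Br)Br
Why: conversion of a primary allylic alcohol into the bromide through its phosphite ester (SN2 by bromide); the primary, fully conjugated bromide is also the thermodynamically preferred allylic isomer. The product is carried on directly because polyenyl bromides do not keep.

Step 10
Reactants: 12 ethyl (2E,4E,6E,8E)-10-bromo-4,9-dimethyldeca-2,4,6,8-tetraenoate
Product: 13 ethyl (2E,4E,6E,8E)-10-(diethoxyphosphoryl)-4,9-dimethyldeca-2,4,6,8-tetraenoate
Conditions: P(OEt)3 (neat, excess), 90–100 °C, EtBr distilled off
Reagents that add atoms: triethyl phosphite, CCOP(OCC)OCC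
Why: Michaelis–Arbuzov reaction; SN2 attack of phosphorus on the primary allylic bromide is followed by dealkylation of the phosphonium ion by bromide, and volatile bromoethane leaves the mixture.

Step 11
Reactants: 8 (2E,4E)-5-[(1R,2R)-1,2-dihydroxy-2,6,6-trimethylcyclohexyl]-3-methylpenta-2,4-dienal; 13 ethyl (2E,4E,6E,8E)-10-(diethoxyphosphoryl)-4,9-dimethyldeca-2,4,6,8-tetraenoate
Product: 14 ethyl (2E,4E,6E,8E,10E,12E,14E)-15-[(1R,2R)-1,2-dihydroxy-2,6,6-trimethylcyclohexyl]-4,9,13-trimethylpentadeca-2,4,6,8,10,12,14-heptaenoate
Conditions: 13 (1.3 equiv), NaN(SiMe3)2 (1.2 equiv), THF, −78 °C; then 8 (1.0 equiv), −78 to 0 °C, dark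
Reagents that add atoms: none
Why: Horner–Wadsworth–Emmons olefination with a vinylogous phosphonoacetate; the delocalised carbanion of 13 adds through its phosphorus-bearing carbon to the aldehyde, and syn-elimination of diethyl phosphate from the equilibrated adduct should give the 11E alkene. The base is consumed by 13 before 8 is added, so the tertiary hydroxyl groups are not deprotonated; the ring stereocentres are remote and untouched.

Step 12
Reactants: 14 ethyl (2E,4E,6E,8E,10E,12E,14E)-15-[(1R,2R)-1,2-dihydroxy-2,6,6-trimethylcyclohexyl]-4,9,13-trimethylpentadeca-2,4,6,8,10,12,14-heptaenoate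
Product: 16 (5R,6R)-5,6-dihydroxy-5,6-dihydro-10'-apo-β-caroten-10'-oic acid (azafrin), via lithium carboxylate 15 (not isolated)
Conditions: LiOH·H2O (5 equiv), THF/MeOH/H2O, 40 °C, argon, dark; then 10% aq. citric acid to pH 4–5, 0 °C
Reagents that add atoms: lithium hydroxide, [Li+].[OH-]
Why: saponification of the conjugated ethyl ester by acyl–oxygen cleavage; the glycol and the polyene should be inert to aqueous hydroxide under argon in the dark. Acidifying only to pH 4–5 with citric acid in the cold avoids ionisation of the tertiary allylic C6 carbinol.

## Compound list

1 | β-ionone, (E)-4-(2,6,6-trimethylcyclohex-1-en-1-yl)but-3-en-2-one | CC(=O)/C=C/C1=C(C)CCCC1(C)C | starting material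
2 | (5S,6R)-5,6-epoxy-5,6-dihydro-β-ionone, (E)-4-[(1R,6S)-2,2,6-trimethyl-7-oxabicyclo[4.1.0]heptan-1-yl]but-3-en-2-one | CC(=O)/C=C/[C@]12O[C@@]1(C)CCCC2(C)C | intermediate
3 | (5R,6S)-5,6-epoxy-5,6-dihydro-β-ionone, (E)-4-[(1S,6R)-2,2,6-trimethyl-7-oxabicyclo[4.1.0]heptan-1-yl]but-3-en-2-one | CC(=O)/C=C/[C@@]12O[C@]1(C)CCCC2(C)C | intermediate
4 | (5R,6R)-5,6-dihydroxy-5,6-dihydro-β-ionone, (E)-4-[(1R,2R)-1,2-dihydroxy-2,6,6-trimethylcyclohexyl]but-3-en-2-one | CC(=O)/C=C/[C@@]1(O)C(C)(C)CCC[C@@]1(C)O | intermediate
5 | triethyl phosphonoacetate | CCOC(=O)CP(=O)(OCC)OCC | starting material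
6 | ethyl (2E,4E)-5-[(1R,2R)-1,2-dihydroxy-2,6,6-trimethylcyclohexyl]-3-methylpenta-2,4-dienoate | CCOC(=O)/C=C(C)/C=C/[C@@]1(O)C(C)(C)CCC[C@@]1(C)O | intermediate
7 | (1R,2R)-1-[(1E,3E)-5-hydroxy-3-methylpenta-1,3-dien-1-yl]-2,6,6-trimethylcyclohexane-1,2-diol | OC/C=C(C)/C=C/[C@@]1(O)C(C)(C)CCC[C@@]1(C)O | intermediate
8 | (2E,4E)-5-[(1R,2R)-1,2-dihydroxy-2,6,6-trimethylcyclohexyl]-3-methylpenta-2,4-dienal | O=C/C=C(C)/C=C/[C@@]1(O)C(C)(C)CCC[C@@]1(C)O | intermediate
9 | (2E,4E,6E)-2,7-dimethylocta-2,4,6-trienedial | O=C/C(C)=C/C=C/C=C(C)/C=O | starting material
10 | ethyl (2E,4E,6E,8E)-4,9-dimethyl-10-oxodeca-2,4,6,8-tetraenoate | CCOC(=O)/C=C/C(C)=C/C=C/C=C(C)/C=O | intermediate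
11 | ethyl (2E,4E,6E,8E)-10-hydroxy-4,9-dimethyldeca-2,4,6,8-tetraenoate | CCOC(=O)/C=C/C(C)=C/C=C/C=C(C)/CO | intermediate
12 | ethyl (2E,4E,6E,8E)-10-bromo-4,9-dimethyldeca-2,4,6,8-tetraenoate | CCOC(=O)/C=C/C(C)=C/C=C/C=C(C)/CBr | intermediate
13 | ethyl (2E,4E,6E,8E)-10-(diethoxyphosphoryl)-4,9-dimethyldeca-2,4,6,8-tetraenoate | CCOC(=O)/C=C/C(C)=C/C=C/C=C(C)/CP(=O)(OCC)OCC | intermediate
14 | ethyl (2E,4E,6E,8E,10E,12E,14E)-15-[(1R,2R)-1,2-dihydroxy-2,6,6-trimethylcyclohexyl]-4,9,13-trimethylpentadeca-2,4,6,8,10,12,14-heptaenoate | CC(/C=C/C=C(C)/C=C/[C@@]1(O)C(C)(C)CCC[C@@]1(C)O)=C\C=C\C=C(C)\C=C\C(=O)OCC | intermediate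
15 | lithium (2E,4E,6E,8E,10E,12E,14E)-15-[(1R,2R)-1,2-dihydroxy-2,6,6-trimethylcyclohexyl]-4,9,13-trimethylpentadeca-2,4,6,8,10,12,14-heptaenoate | CC(/C=C/C=C(C)/C=C/[C@@]1(O)C(C)(C)CCC[C@@]1(C)O)=C\C=C\C=C(C)\C=C\C(=O)[O-].[Li+] | intermediate (not isolated)
16 | (5R,6R)-5,6-dihydroxy-5,6-dihydro-10'-apo-β-caroten-10'-oic acid (azafrin), (2E,4E,6E,8E,10E,12E,14E)-15-[(1R,2R)-1,2-dihydroxy-2,6,6-trimethylcyclohexyl]-4,9,13-trimethylpentadeca-2,4,6,8,10,12,14-heptaenoic acid | CC(/C=C/C=C(C)/C=C/[C@@]1(O)C(C)(C)CCC[C@@]1(C)O)=C\C=C\C=C(C)\C=C\C(=O)O | target

## Step count and least certain steps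

Total step count: 12 numbered steps. Steps 1 and 2 are one epoxidation in one flask, so the laboratory work comprises 11 operations. Longest linear sequence: 7 steps (1 or 2, then 3, 4, 5, 6, 11, 12) from β-ionone; the C12 branch (steps 7 to 10) joins at step 11.

Step 3 (key step, proposed new method).
- What may go wrong: the enzyme may not accept a fully substituted oxirane at all. It may open both enantiomers at the same carbon (most likely C5), so that the enantiomers give mirror-image diols and the enantiomeric purity collapses. It may hydrolyse only 2 and leave 3, because back-side attack at the neopentyl C6 is the hardest event in the route; the step would then be a kinetic resolution that still delivers 4 from at most half of the material.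
- Fallback (known chemistry): it sets out from the racemate of 2 and 3 and returns at 4. Acid-catalysed hydrolysis (HClO4 cat., THF/H2O, 0 °C) should open the oxide anti, whichever carbon is attacked, to the racemic trans-diol. This is 4 together with its mirror image, (E)-4-[(1S,2S)-1,2-dihydroxy-2,6,6-trimethylcyclohexyl]but-3-en-2-one F1. The two are separated by preparative chromatography on a carbamate-coated polysaccharide chiral stationary phase. Half of the material is lost with F1, but the rest of the route is unchanged.

Step 4.
- What may go wrong: incomplete E-selectivity in the olefination of the methyl ketone, with a laborious 9E/9Z separation. Sluggish addition to the ketone may tempt the use of excess base, which would generate the C5 alkoxide and trigger vinylogous retro-aldol fragmentation of the C5–C6 bond.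
- Fallback: it sets out from 4 and returns at 6, and changes the protecting-group strategy. Silylation with N-(trimethylsilyl)imidazole (DMF, 60 °C) gives (E)-4-[(1R,2R)-2,6,6-trimethyl-1,2-bis(trimethylsilyloxy)cyclohexyl]but-3-en-2-one F2. Its olefination with 5 and NaH can then be driven with excess reagent and heat without any alkoxide being present, giving ethyl (2E,4E)-3-methyl-5-[(1R,2R)-2,6,6-trimethyl-1,2-bis(trimethylsilyloxy)cyclohexyl]penta-2,4-dienoate F3. Bu4NF in THF at 0 °C removes both silyl groups to give 6.

Step 11.
- What may go wrong: loss of geometric integrity at C13=C14 in the delocalised carbanion, bond formation through a remote carbon of that anion, incomplete E-selectivity at C11=C12, or base-triggered fragmentation of 8 if free amide base reaches the hydroxyl groups.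
- Fallback: it sets out from 12 and returns at 14, and replaces the phosphonate carbanion by a base-free Wittig reaction followed by isomer convergence. PPh3 in EtOAc at room temperature converts 12 into [(2E,4E,6E,8E)-10-ethoxy-2,7-dimethyl-10-oxodeca-2,4,6,8-tetraenyl]triphenylphosphonium bromide F4. Heating F4 with 8 in EtOH and 1,2-epoxybutane (the oxirane scavenges HBr, so no strong base is present) should give 14 mixed with its 11Z isomer, ethyl (2E,4E,6E,8E,10Z,12E,14E)-15-[(1R,2R)-1,2-dihydroxy-2,6,6-trimethylcyclohexyl]-4,9,13-trimethylpentadeca-2,4,6,8,10,12,14-heptaenoate F5. The 11Z bond is sterically hindered, so gentle heating in heptane/EtOH in the dark is expected to convert F5 into all-E 14.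

Step 6.
- What may go wrong: oxidative cleavage of the glycol, or E/Z drift of the dienal during oxidation and work-up.
- Fallback: it sets out from 4 and returns at 8, and avoids the alcohol oxidation altogether. Horner–Wadsworth–Emmons reaction of 4 with diethyl (cyanomethyl)phosphonate (preformed with NaH, THF) gives (2E,4E)-5-[(1R,2R)-1,2-dihydroxy-2,6,6-trimethylcyclohexyl]-3-methylpenta-2,4-dienenitrile F6 after removal of the 9Z isomer. Half-reduction with i-Bu2AlH (toluene, −78 °C) and hydrolysis of the aluminium aldimine on wet silica gel gives 8 directly. This also saves one step, at the price of a probably lower E-selectivity in the olefination.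

## Further compounds

F1 | step 3 | (E)-4-[(1S,2S)-1,2-dihydroxy-2,6,6-trimethylcyclohexyl]but-3-en-2-one | CC(=O)/C=C/[C@]1(O)C(C)(C)CCC[C@]1(C)O
F2 | step 4 | (E)-4-[(1R,2R)-2,6,6-trimethyl-1,2-bis(trimethylsilyloxy)cyclohexyl]but-3-en-2-one | CC(=O)/C=C/[C@@]1(O[Si](C)(C)C)C(C)(C)CCC[C@@]1(C)O[Si](C)(C)C
F3 | step 4 | ethyl (2E,4E)-3-methyl-5-[(1R,2R)-2,6,6-trimethyl-1,2-bis(trimethylsilyloxy)cyclohexyl]penta-2,4-dienoate | CCOC(=O)/C=C(C)/C=C/[C@@]1(O[Si](C)(C)C)C(C)(C)CCC[C@@]1(C)O[Si](C)(C)C
F4 | step 11 | [(2E,4E,6E,8E)-10-ethoxy-2,7-dimethyl-10-oxodeca-2,4,6,8-tetraenyl]triphenylphosphonium bromide | CCOC(=O)/C=C/C(C)=C/C=C/C=C(C)/C[P+](c1ccccc1)(c1ccccc1)c1ccccc1.[Br-]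
F5 | step 11 | ethyl (2E,4E,6E,8E,10Z,12E,14E)-15-[(1R,2R)-1,2-dihydroxy-2,6,6-trimethylcyclohexyl]-4,9,13-trimethylpentadeca-2,4,6,8,10,12,14-heptaenoate | CCOC(=O)/C=C/C(C)=C/C=C/C=C(C)/C=C\C=C(C)\C=C\[C@@]1(O)C(C)(C)CCC[C@@]1(C)O
F6 | step 6 | (2E,4E)-5-[(1R,2R)-1,2-dihydroxy-2,6,6-trimethylcyclohexyl]-3-methylpenta-2,4-dienenitrile | N#C/C=C(C)/C=C/[C@@]1(O)C(C)(C)CCC[C@@]1(C)O
A1 | alternative 1 | 2,2-dimethyl-6-oxoheptanal | CC(=O)CCCC(C)(C)C=O
A2 | alternative 1 | (R)-2-hydroxy-2,6,6-trimethylcyclohexan-1-one | O=C1C(C)(C)CCC[C@@]1(C)O
A3 | alternative 2 | (1R,2R)-1-[(E)-but-1-en-3-ynyl]-2,6,6-trimethyl-1,2-bis(trimethylsilyloxy)cyclohexane | C#C/C=C/[C@@]1(O[Si](C)(C)C)C(C)(C)CCC[C@@]1(C)O[Si](C)(C)C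
A4 | alternative 2 | methyl (2E,4E,6E,8E,10E)-11-iodo-4,9-dimethylundeca-2,4,6,8,10-pentaenoate | COC(=O)/C=C/C(C)=C/C=C/C=C(C)/C=C/I
A5 | alternative 2 | methyl (2E,4E,6E,8E,10E,12E,14E)-4,9,13-trimethyl-15-[(1R,2R)-2,6,6-trimethyl-1,2-bis(trimethylsilyloxy)cyclohexyl]pentadeca-2,4,6,8,10,12,14-heptaenoate | CC(/C=C/C=C(C)/C=C/[C@@]1(O[Si](C)(C)C)C(C)(C)CCC[C@@]1(C)O[Si](C)(C)C)=C\C=C\C=C(C)\C=C\C(=O)OC
A6 | alternative 3 | methyl (2E,4E)-6-{[(2E,4E,6E,8E)-9-[(1R,2R)-1,2-dihydroxy-2,6,6-trimethylcyclohexyl]-3,7-dimethylnona-2,4,6,8-tetraenyl]sulfonyl}-4-methylhexa-2,4-dienoate | COC(=O)/C=C/C(C)=C/CS(=O)(=O)C/C=C(C)/C=C/C=C(C)/C=C/[C@@]1(O)C(C)(C)CCC[C@@]1(C)O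
A7 | alternative 3 | methyl (2E,4E,6E,8E,10E,12E,14E)-15-[(1R,2R)-1,2-dihydroxy-2,6,6-trimethylcyclohexyl]-4,9,13-trimethylpentadeca-2,4,6,8,10,12,14-heptaenoate | CC(/C=C/C=C(C)/C=C/[C@@]1(O)C(C)(C)CCC[C@@]1(C)O)=C\C=C\C=C(C)\C=C\C(=O)OC
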